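**Retrosynthetic overview**
1. Broussonol A ⇐ acid removal of the 5-O-MOM group from an 8-(1,1-dimethylallyl) flavonol that already carries the dimethylchromene.
2. Key disconnection: that flavonol ⇐ one open-chain 2'-hydroxychalcone with a 4'-O-prenyl ether (ring A) and a 1,1-dimethylpropargyl ether (ring B). One pot runs an aromatic Claisen shift, a propargyl Claisen/[1,5]-H/oxa-6π sequence and an oxa-Michael closure on heating, then alkaline H2O2 raises ring C to the flavonol level.
3. Chalcone ⇐ Claisen–Schmidt condensation of a desymmetrised phloroacetophenone ether with a mono-propargylated protocatechualdehyde.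
4. Fragments ⇐ 2,4,6-trihydroxyacetophenone + prenyl bromide (+ MOMCl), and 3,4-dihydroxybenzaldehyde + 3-chloro-3-methylbut-1-yne.
5. Ring order: rings A and B are bought; pyran ring D and pyranone ring C both close in step 5; only deprotection follows.

Assumption: the target SMILES has no stereocentre, so "single enantiomer" is read as the achiral compound drawn; the C-2/C-3 stereocentres of the flavanone-type intermediates are racemic and are destroyed within step 5.

**Route**

Step 1
Reactants: 1 2,4,6-trihydroxyacetophenone; 2 prenyl bromide (1-bromo-3-methylbut-2-ene)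
Product: 3 1-[2,6-dihydroxy-4-(3-methylbut-2-enyloxy)phenyl]ethanone
Conditions: K2CO3 (1.1 equiv), acetone, reflux, 6 h
Reagents that add atoms: none
Why: Williamson etherification; with one equivalent of weak base only the 4-OH, the most acidic hydroxyl and the only one not hydrogen-bonded to the ketone, is ionised and O-alkylated by the primary allylic bromide.

Step 2
Reactants: 3 1-[2,6-dihydroxy-4-(3-methylbut-2-enyloxy)phenyl]ethanone
Product: 4 1-[2-hydroxy-6-(methoxymethoxy)-4-(3-methylbut-2-enyloxy)phenyl]ethanone
Conditions: MOMCl (1.15 equiv), i-Pr2NEt (1.5 equiv), CH2Cl2, 0 °C to rt, 3 h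
Reagents that add atoms: chloromethyl methyl ether (MOMCl), COCCl
Why: MOM ether (acetal) formation at one of the two equivalent chelated hydroxyls; the remaining hydroxyl is then locked in a strong hydrogen bond to the ketone and stays free, which separates the future O-1 from the future 5-OH.

Step 3
Reactants: 5 3,4-dihydroxybenzaldehyde; 6 3-chloro-3-methylbut-1-yne
Product: 7 3-hydroxy-4-[(2-methylbut-3-yn-2-yl)oxy]benzaldehyde
Conditions: K2CO3 (1.1 equiv), KI (10 mol %), CuI (2 mol %), acetone, N2, reflux, 16 h
Reagents that add atoms: none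
Why: Copper-assisted O-propargylation (Williamson-type, through a copper allenylidene/propargyl cation equivalent) of the 4-OH, whose phenoxide forms selectively because it is para to the formyl group and clearly more acidic than the 3-OH.

Step 4
Reactants: 4 1-[2-hydroxy-6-(methoxymethoxy)-4-(3-methylbut-2-enyloxy)phenyl]ethanone; 7 3-hydroxy-4-[(2-methylbut-3-yn-2-yl)oxy]benzaldehyde
Product: 8 (E)-1-[2-hydroxy-6-(methoxymethoxy)-4-(3-methylbut-2-enyloxy)phenyl]-3-{3-hydroxy-4-[(2-methylbut-3-yn-2-yl)oxy]phenyl}prop-2-en-1-one
Conditions: KOH (50% aq, 10 equiv), EtOH, rt, 36 h; then AcOH to pH 6, 0 °C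
Reagents that add atoms: none
Why: Claisen–Schmidt aldol condensation; E1cB dehydration gives the conjugated (E)-enone, and the MOM acetal, both ethers and the terminal alkyne are base-stable (the aldehyde OH is meta to the formyl group, so its phenoxide does not deactivate it).

Step 5
Reactants: 8 (E)-1-[2-hydroxy-6-(methoxymethoxy)-4-(3-methylbut-2-enyloxy)phenyl]-3-{3-hydroxy-4-[(2-methylbut-3-yn-2-yl)oxy]phenyl}prop-2-en-1-one
Product: 12 3,7-dihydroxy-2-(8-hydroxy-2,2-dimethyl-2H-chromen-6-yl)-5-(methoxymethoxy)-8-(2-methylbut-3-en-2-yl)-4H-chromen-4-one, via open chalcone 9 (not isolated), via flavanone 10 (not isolated), via trans-dihydroflavonol 11 (not isolated)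
Conditions: N-methyl-2-pyrrolidone (NMP, 0.1 M, degassed), PhNEt2 (2 equiv), Ar, 190 °C, 3 h; cool to 0 °C, add MeOH, NaOH (15% aq, 10 equiv), H2O2 (30% aq, 10 equiv), 0 °C to rt, 12 h; Na2SO3 (aq), 0 °C; AcOH to pH 6
Reagents that add atoms: hydrogen peroxide, OO
Why: Proposed new method: one pot in two stages — on heating, an aromatic Claisen [3,3] shift of the prenyl ether to C-3' (directed there by bond fixation from the chelated 2'-OH, with the para position blocked by the acyl group so no Claisen–Cope escape) gives the 1,1-dimethylallyl group, a propargyl Claisen shift/enolisation/[1,5]-H shift/oxa-6π electrocyclisation closes pyran ring D to give chalcone 9, and the 2'-OH then adds to the enone (amine-assisted oxa-Michael) to close ring C as flavanone 10; in the second stage NaOH reopens 10 to the 2'-oxido form of 9 (retro-oxa-Michael), which undergoes Algar–Flynn–Oyamada oxidative cyclisation (β-attack favoured by the para-oxygenated ring B, and only the 2'-oxygen is free to close) through trans-dihydroflavonol 11 to flavonol 12; the closest known reactions are the thermal Claisen rearrangement of aryl prenyl ethers, the thermal aryl 1,1-dimethylpropargyl ether to 2,2-dimethylchromene rearrangement, the chalcone–flavanone isomerisation and the alkaline H2O2 oxidation of flavanones to flavonols; the stereocentres of 10 and 11 form racemic and are removed on oxidation to 12.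

Step 6
Reactants: 12 3,7-dihydroxy-2-(8-hydroxy-2,2-dimethyl-2H-chromen-6-yl)-5-(methoxymethoxy)-8-(2-methylbut-3-en-2-yl)-4H-chromen-4-one
Product: 13 Broussonol A
Conditions: HCl (37% aq, 0.3 equiv), MeOH, 45 °C, 3 h
Reagents that add atoms: none
Why: Acid-catalysed transacetalisation of the MOM acetal to methanol frees the 5-OH, which lies peri to the carbonyl and is released easily; catalytic acid at 45 °C leaves the chromene and the 1,1-dimethylallyl group untouched, and no stereocentre is present.

**Compound list**
1 | 2,4,6-trihydroxyacetophenone | CC(=O)c1c(O)cc(O)cc1O | starting material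
2 | prenyl bromide (1-bromo-3-methylbut-2-ene) | CC(C)=CCBr | starting material
3 | 1-[2,6-dihydroxy-4-(3-methylbut-2-enyloxy)phenyl]ethanone | CC(=O)c1c(O)cc(OCC=C(C)C)cc1O | intermediate
4 | 1-[2-hydroxy-6-(methoxymethoxy)-4-(3-methylbut-2-enyloxy)phenyl]ethanone | CC(=O)c1c(O)cc(OCC=C(C)C)cc1OCOC | intermediate
5 | 3,4-dihydroxybenzaldehyde | O=Cc1ccc(O)c(O)c1 | starting material
6 | 3-chloro-3-methylbut-1-yne | C#CC(C)(C)Cl | starting material
7 | 3-hydroxy-4-[(2-methylbut-3-yn-2-yl)oxy]benzaldehyde | O=Cc1ccc(OC(C)(C)C#C)c(O)c1 | intermediate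
8 | (E)-1-[2-hydroxy-6-(methoxymethoxy)-4-(3-methylbut-2-enyloxy)phenyl]-3-{3-hydroxy-4-[(2-methylbut-3-yn-2-yl)oxy]phenyl}prop-2-en-1-one | COCOc1cc(OCC=C(C)C)cc(O)c1C(=O)/C=C/c1ccc(OC(C)(C)C#C)c(O)c1 | intermediate
9 | open chalcone (not isolated): (E)-1-[2,4-dihydroxy-6-(methoxymethoxy)-3-(2-methylbut-3-en-2-yl)phenyl]-3-(8-hydroxy-2,2-dimethyl-2H-chromen-6-yl)prop-2-en-1-one | COCOc1cc(O)c(C(C)(C)C=C)c(O)c1C(=O)/C=C/c1cc(O)c2OC(C)(C)C=Cc2c1 | intermediate
10 | flavanone (not isolated): racemic 7-hydroxy-2-(8-hydroxy-2,2-dimethyl-2H-chromen-6-yl)-5-(methoxymethoxy)-8-(2-methylbut-3-en-2-yl)-2,3-dihydro-4H-chromen-4-one | COCOc1cc(O)c(C(C)(C)C=C)c2OC(CC(=O)c12)c1cc(O)c2OC(C)(C)C=Cc2c1 | intermediate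
11 | trans-dihydroflavonol (not isolated; racemic, one enantiomer drawn): trans-3,7-dihydroxy-2-(8-hydroxy-2,2-dimethyl-2H-chromen-6-yl)-5-(methoxymethoxy)-8-(2-methylbut-3-en-2-yl)-2,3-dihydro-4H-chromen-4-one | CC1(C)C=Cc2cc(cc(O)c2O1)[C@@H]3[C@H](C(=O)c4c(OCOC)cc(O)c(C(C)(C)C=C)c4O3)O | intermediate
12 | MOM-protected flavonol: 3,7-dihydroxy-2-(8-hydroxy-2,2-dimethyl-2H-chromen-6-yl)-5-(methoxymethoxy)-8-(2-methylbut-3-en-2-yl)-4H-chromen-4-one | COCOc1cc(O)c(C(C)(C)C=C)c2oc(-c3cc(O)c4OC(C)(C)C=Cc4c3)c(O)c(=O)c12 | intermediate
13 | Broussonol A: 3,5,7-trihydroxy-2-(8-hydroxy-2,2-dimethyl-2H-chromen-6-yl)-8-(2-methylbut-3-en-2-yl)-4H-chromen-4-one (achiral) | C=CC(C)(C)c1c(O)cc(O)c2c(=O)c(O)c(-c3cc(O)c4c(c3)C=CC(C)(C)O4)oc12 | target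

**Totals**
Total step count: 6. Longest linear sequence: 5 (steps 1, 2, 4, 5, 6); step 3 is the one-step side branch.

**Three steps most likely to fail**

Step 5 (thermal cascade and oxidation in one pot). The risks are:
- prenyl migration to C-5' if ring C closes before the Claisen shift and the chelation control is lost;
- abnormal Claisen or dihydrofuran formation at the new ortho-(1,1-dimethylallyl)phenol on long heating;
- in the oxidation stage, diversion of the 6'-alkoxy chalcone to an aurone by α-attack, and slow peroxide addition because of the 7-oxido group and the hindered 2'-oxygen.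

Fallback: close ring C oxidatively first, while the 7-oxygen is still capped as its prenyl ether, and run the rearrangements afterwards in a separate flask. Algar–Flynn–Oyamada oxidation of chalcone 8 (NaOH, H2O2, MeOH/THF, 0 °C to rt) gives 3-hydroxy-2-{3-hydroxy-4-[(2-methylbut-3-yn-2-yl)oxy]phenyl}-5-(methoxymethoxy)-7-(3-methylbut-2-enyloxy)-4H-chromen-4-one F1. Heating F1 in PhNEt2 at 190 °C moves the prenyl group from O-7 to C-8 (bond fixation of the chromone favours C-8, and there is no free para site) and closes ring D. This gives MOM-protected flavonol 12, which goes into step 6. This fallback sets out from 8 and returns at 12.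

Step 1 (selective 4-O-prenylation). The risks are C-prenylation and double alkylation of the ambident phloroglucinol-type anion. Fallback: Mitsunobu etherification of 1 with 3-methylbut-2-en-1-ol (PPh3, DIAD, THF, 0 °C to rt). This engages only the most acidic, non-chelated 4-OH of the neutral phenol and avoids a free carbon-nucleophilic phenoxide. It sets out from 1 and returns at 3; no new compound is made (F0).

Step 3 (selective mono-propargylation of the catechol). The risks are alkylation at the 3-OH, double alkylation, and loss of the tertiary chloride by elimination before the weakly nucleophilic 4-phenoxide reacts. Fallback: differentiate the two oxygens through the dianion before the propargyl group is introduced. Treating 5 with NaH (2.2 equiv) in DMF at 0 °C and then MOMCl (1.0 equiv) alkylates the more nucleophilic 3-oxide and gives 4-hydroxy-3-(methoxymethoxy)benzaldehyde F2. The single remaining phenol is then alkylated with an excess of 6 (K2CO3, KI, CuI, acetone, reflux) to give 3-(methoxymethoxy)-4-[(2-methylbut-3-yn-2-yl)oxy]benzaldehyde F3. Brief treatment of F3 with catalytic HCl in MeOH at 40 °C removes the MOM group and gives 7. This fallback sets out from 5 and returns at 7.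

**Further compounds**
F1 | step 5 | 3-hydroxy-2-{3-hydroxy-4-[(2-methylbut-3-yn-2-yl)oxy]phenyl}-5-(methoxymethoxy)-7-(3-methylbut-2-enyloxy)-4H-chromen-4-one | COCOc1cc(OCC=C(C)C)cc2oc(-c3ccc(OC(C)(C)C#C)c(O)c3)c(O)c(=O)c12
F0 | step 1 | none | none
F2 | step 3 | 4-hydroxy-3-(methoxymethoxy)benzaldehyde | O=Cc1ccc(O)c(OCOC)c1
F3 | step 3 | 3-(methoxymethoxy)-4-[(2-methylbut-3-yn-2-yl)oxy]benzaldehyde | O=Cc1ccc(OC(C)(C)C#C)c(OCOC)c1
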